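The readings are calculated on assumed constants; the scatter is artificial.

The time of reading means little until you know how long the flask would need for its whole charge at its own pace. Call that the charge time; the number to find is reading time over charge time, the share of substrate turned into target for as long as that pace holds.

| setting | summer | spring | epsilon | beta |
|---|---|---|---|---|
| substrate | 0.50 M | 0.50 M | 0.50 M | 0.50 M |
| coupling partner | 0.45 M | 1 M | 1.50 M | 0.550 M |
| free catalyst | 0.50 mM | 0.50 mM | 0.50 mM | 0.50 mM |
| remark | run made earlier | run made earlier |  |  |
| time |  |  | 2.0 min | 6.0 min |

| run | time / min | target / % |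
|---|---|---|
| summer | 0.500 | 0.9 |
| summer | 1.33 | 5.3 |
| summer | 2.50 | 12.2 |
| summer | 4.00 | 14.4 |
| spring | 0.333 | 1.7 |
| spring | 0.833 | 4.3 |
| spring | 2.00 | 9.5 |
| spring | 4.00 | 18.6 |

(readings scatter by 1 percentage point)

- the flask that ends with the higher amount of target, in percent of the substrate charged, or "neither" when 2 percentage points or less lies between them (epsilon / beta / neither)
- final target, as a percentage of the substrate charged, in epsilon
- final target, as a percentage of the substrate charged, in beta



Spring's last reading gives a charge time of 21.5 min and summer's gives 27.8 min. Follow one catalyst molecule round: I assume each round costs a wait for coupling partner, inversely proportional to the partner charge, plus a fixed stretch, as in saturation kinetics. The two runs then split the charge time, and each flask gets its own: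

wait at spring's partner charge: 5.13 min

fixed stretch: 16.4 min

epsilon: 2.0 min over 19.8 min gives 10.1%

beta: 6.0 min over 25.7 min gives 23.3%

Is one number enough? Summer's reading at 2.50 min stands 3.2 percentage points above its line, against a scatter of 1 point, so my beta carries that doubt. The choice of flask holds up better: summer's last reading of 14.4% already exceeds epsilon's number by 4.3 points.

The forecast names beta, with 9.6% (8.3% to 11.5%) for epsilon and 20% (15% to 28%) for beta, holding that “summer stalls clearly after about 2.5 min”. My beta stands higher, as my straight line carries no stall.

The flask gives beta, with 10.1% in epsilon and 23.3% in beta.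

    coupling partner + free catalyst ⇌ catalyst intermediate A (K = 40.0 L mol⁻¹, k = 360 L mol⁻¹ min⁻¹)
    catalyst intermediate A ⇌ released group + catalyst intermediate B (K = 0.200 M, k = 18000 min⁻¹)
    substrate + catalyst intermediate B → catalyst intermediate C (k = 350 L mol⁻¹ min⁻¹)
    catalyst intermediate C → catalyst intermediate D (k = 210 min⁻¹)
    catalyst intermediate D → free catalyst + target (k = 170 min⁻¹)
    substrate + target → side product (k = 0.0150 L mol⁻¹ min⁻¹)
    released group → by-product carried off (k = 0.780 min⁻¹)
    substrate + free catalyst ⇌ idle complex, settled at all times (K = 0.640 L mol⁻¹)

Free catalyst stands at 23.9% of the catalyst charged in beta at 6.00 min, more than the 9.49% in epsilon at 2.00 min. Beta's charge time of 25.7 min, held against a reading at 4.0 min, gives 15.6%, and the same flask read then holds 16.0% target.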